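Target in the elm flask stood still: its readings from 15.0 h to 50.0 h average 45.1 % of the substrate charged, and the substrate reading was 0 % at 30.0 h. These are the flasks, the readings and the questions.

all flasks: temperature 0 °C
- elm: substrate 0.15 M; partner A 0.30 M; partner B 0.60 M; the very flask that is asked about, followed so far
- birch: substrate 0.075 M; partner A 0.30 M; partner B 0.60 M; run made earlier
- flask: substrate 0.15 M; partner A 0.300 M; partner B 0.600 M; time 2.0 d

elm run (percent of the substrate charged)

| time / h | target / % | substrate / % |
|---|---|---|
| 6.00 | 40.8 | 19.8 |
| 15.0 | 44.9 | 3.2 |
| 20.0 | 45.2 | 1.7 |
| 30.0 | 44.9 | 0 |
| 40.0 | 44.9 | 0.2 |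
| 50.0 | 45.4 | 0.3 |

birch run (percent of the substrate charged)

| time / min | target / % | substrate / % |
|---|---|---|
| 8.00 | 0.6 | 93.4 |
| 12.0 | 1.4 | 90.9 |
| 20.0 | 3.7 | 85.9 |
| 30.0 | 6.7 | 81.8 |
| 50.0 | 11.1 | 72.3 |
| 60.0 | 13.3 | 68.4 |
| 120 | 24.6 | 49.9 |

(readings scatter by 0.3 percentage points)

- winter: at 2.0 d take out 90 % of the target then present, then wait 15 h
- summer: at 2.0 d raise the temperature by 25 K, then wait 15 h
- midnight: at 2.0 d add partner A, 50.0 % of the amount charged, then wait 15 h
- dawn: change nothing and wait 15 h more

- target taken out counts as made
- the numbers in the tables scatter with a standard deviation of 0.3 percentage points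
- steps that have been proposed: substrate + partner B -> open intermediate; partner B + partner A -> second intermediate; open intermediate + second intermediate -> target; 2 second intermediate -> homo product; substrate -> decomposition product
- the earlier runs do not show what temperature does; that part of a forecast is a guess
- additions bring no volume worth counting

- target, in percent of the substrate first charged, at 2.0 d
- which option adds most target ("none" when 2 percentage points or less is all one gets) (winter / summer / midnight / dawn / none)
- target present, with what was taken out counted in, in percent of the substrate first charged, after summer
- target present, with what was taken out counted in, in percent of the substrate first charged, after midnight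

I took that plateau as the value at the asked time and wondered what could still feed the flask. In the proposed steps, partner A and substrate each take one partner B. That gives a budget, the spare partner B: the charge of partner B less the charges of partner A and substrate.

    spare partner B = 0.600 M − 0.300 M − 0.15 M = 0.150 M

The second way uses rates instead. Birch, with less substrate, ran close to pseudo-first-order: from 12.0 min to 120 min it lost substrate at 0.333 /h, with about 0.278 M partner B free. That constant borrows the count for birch, but the elm rate is a new reading. Elm lost substrate from 6.00 h to 15.0 h at 0.203 /h, slower than birch.

    rate constant = 0.333 /h / 0.278 M = 1.20 /M/h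
    free partner B in elm, less the substrate still to react = 0.152 M

The two ways agree, so I trusted the count: in elm, partner A and the substrate had each taken their partner B. That leaves 0.0824 M waiting as open intermediate. Dawn, winter and summer bring no partner A, so I expected nothing from them, though temperature stayed a guess. Midnight brings 0.150 M, which the spare just covers. In elm the first charge of partner A put a share of 0.225 into target. That share on the addition gives 67.6 %, and I expected more, for the open intermediate already stood ready, while birch read 0.6 % target at 8.00 min.

The forecast gave 45.1 %, midnight, 45.3 % and 57 %, lower than my figure, on the ground “Adding A with the remaining B”.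

The simulation gave 45.0 %, then 45.0 % after summer and 93.3 % after midnight. At 48.0 h elm held 54.9 % open intermediate and 0 % of partner A. The gain is 0.0725 M of target, a share of 0.483 of the spare.

    substrate + partner B → open intermediate (k = 1.20 /M/h, Ea = 48.0 kJ/mol)
    partner B + partner A → second intermediate (k = 25.0 /M/h, Ea = 60.0 kJ/mol)
    open intermediate + second intermediate → target (k = 7.40 /M/h, Ea = 55.0 kJ/mol)
    2 second intermediate → homo product (k = 3.60 /M/h, Ea = 46.0 kJ/mol)
    substrate → decomposition product (k = 2.20 × 10⁻⁴ /h, Ea = 109 kJ/mol)
    (constants at 0 °C)

The neighbour charged with 0.38 M substrate has a negative spare, short by 0.0800 M, so I reckoned 21.1 % of its substrate unreacted. Computed, that neighbour kept 21 % substrate at 48.0 h, with 0.108 % partner B.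

The data come from a simulation for an exercise; noise was put on by code.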